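**Plan**

1. Numbering used throughout: lactone carbonyl C1, then C2(Me), C3(=O), C4(OH)(CH2OH), C5, C6(OMe)=C7, C8(Me), C9, C10(=CH2), C11=C12(Me), C13(Et)–O.
2. Retrosynthetic cuts: C1–C2 (ring closure), O–C1 (carbonyl from CDI), C10–C11 (Suzuki–Miyaura), C6–OMe (copper C–O coupling), C5–C6 (acetylide + epoxide).
3. Forward: alkyne C6–C10 + epoxide C3–C5 → tethered hydrosilylation → vinyl iodide → methyl enol ether → C3 ketone → diene with C11–C13 → imidazole-1-carboxylate → the only ring (14-membered) closed last by C-acylation → desilylation.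
4. Stereochemistry: C8 by Evans alkylation; C4 by Sharpless kinetic resolution; C13 from (S)-pent-1-yn-3-ol; C6=C7 by syn-hydrosilylation followed by two retentive substitutions; C11=C12 by anti-carbomagnesiation; C2 by equilibration in the macrocycle.
5. Enabling feature: ketone C3 lies between the fully substituted C4 and C2H2, so it has a single enolisable side; the new C1–C2–C3 unit is a 1,3-dicarbonyl with one acidic H, whose chelated enolate is the thermodynamic sink; the ring-cis alkenes C6=C7 and C11=C12 and quaternary C4 pre-bend the chain for the 14-membered ring.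

Key step: step 21

Assumption: the (2R) configuration is taken to be the thermodynamically preferred C2 epimer of the 14-membered 2-methyl-3-oxo lactone, since C2 equilibrates through the enol in steps 21 and 22.

**Step 1**
Reactants: 1 (R)-4-benzyl-3-propanoyl-1,3-oxazolidin-2-one; 2 2,3-dibromoprop-1-ene
Product: 4 (R)-4-benzyl-3-[(2S)-4-bromo-2-methylpent-4-enoyl]-1,3-oxazolidin-2-one, via sodium enolate 3 (not isolated)
Conditions: NaHMDS, THF, −78 °C; then 2, −78 → −40 °C
Reagents that add atoms: none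
Why: Evans alkylation: the chelated (Z)-sodium enolate is alkylated by the allylic bromide on the face away from the benzyl group, which sets C8 as (S).

**Step 2**
Reactants: 4 (R)-4-benzyl-3-[(2S)-4-bromo-2-methylpent-4-enoyl]-1,3-oxazolidin-2-one
Product: 5 (2S)-4-bromo-2-methylpent-4-en-1-ol
Conditions: LiBH4, MeOH (1 equiv), Et2O, 0 °C
Reagents that add atoms: none
Why: Reductive cleavage of the N-acyl oxazolidinone by borohydride should give the primary alcohol without touching the stereocentre or the vinyl bromide.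

**Step 3**
Reactants: 5 (2S)-4-bromo-2-methylpent-4-en-1-ol
Product: 6 (2S)-4-bromo-2-methylpent-4-enal
Conditions: Dess–Martin periodinane, NaHCO3, CH2Cl2, 0 °C → rt (used crude)
Reagents that add atoms: none
Why: Dess–Martin oxidation gives the α-branched aldehyde under buffered, non-enolising conditions.

**Step 4**
Reactants: 6 (2S)-4-bromo-2-methylpent-4-enal
Product: 7 (3S)-5-bromo-3-methylhex-5-en-1-yne
Conditions: dimethyl (1-diazo-2-oxopropyl)phosphonate, K2CO3, MeOH, 0 °C → rt
Reagents that add atoms: dimethyl (1-diazo-2-oxopropyl)phosphonate, COP(=O)(OC)C(=[N+]=[N-])C(C)=O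
Why: Ohira–Bestmann (Seyferth–Gilbert) homologation converts the aldehyde into the terminal alkyne under mild carbonate conditions that should leave the α-stereocentre intact.

**Step 5**
Reactants: 8 2-bromoprop-2-en-1-ol; 9 propanal
Product: 11 (±)-2-methylidenepentane-1,3-diol, via dilithio alkoxide 10 (not isolated)
Conditions: t-BuLi (3.1 equiv), Et2O, −78 → 0 °C; then 9, −78 °C; aq NH4Cl
Reagents that add atoms: none
Why: O–H deprotonation and bromine–lithium exchange give the O,2-dilithio allyl alcohol (the alkoxide is no leaving group, so no allene forms), which adds to the aldehyde as a 2-(hydroxymethyl)vinyl anion.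

**Step 6**
Reactants: 11 (±)-2-methylidenepentane-1,3-diol
Product: 12 (±)-2-{[(tert-butyldimethylsilyl)oxy]methyl}pent-1-en-3-ol
Conditions: TBSCl (1.05 equiv), imidazole, CH2Cl2, −20 → 0 °C
Reagents that add atoms: tert-butyldimethylsilyl chloride, CC(C)(C)[Si](C)(C)Cl
Why: The primary allylic hydroxyl is silylated much faster than the secondary one.

**Step 7**
Reactants: 12 (±)-2-{[(tert-butyldimethylsilyl)oxy]methyl}pent-1-en-3-ol
Product: 13 (1R)-1-[(2R)-2-{[(tert-butyldimethylsilyl)oxy]methyl}oxiran-2-yl]propan-1-ol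
Conditions: Ti(OiPr)4, D-(−)-diisopropyl tartrate, t-BuOOH (0.5 equiv), 4 Å MS, CH2Cl2, −20 °C
Reagents that add atoms: tert-butyl hydroperoxide, CC(C)(C)OO
Why: Sharpless kinetic resolution: with the D-(−)-tartrate the (R)-alcohol is epoxidised fast on the face that gives the erythro epoxy alcohol, which sets the later C4 carbinol, and the (S)-alcohol is left behind.

**Step 8**
Reactants: 13 (1R)-1-[(2R)-2-{[(tert-butyldimethylsilyl)oxy]methyl}oxiran-2-yl]propan-1-ol
Product: 14 trimethylsilyl ether of 13
Conditions: TMSCl, Et3N, CH2Cl2, 0 °C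
Reagents that add atoms: chlorotrimethylsilane, C[Si](C)(C)Cl
Why: The secondary hydroxyl is masked as a labile silyl ether so that it neither quenches the acetylide nor binds BF3 in the next step.

**Step 9**
Reactants: 7 (3S)-5-bromo-3-methylhex-5-en-1-yne; 14 trimethylsilyl ether of 13
Product: 17 (3R,4R,8S)-10-bromo-4-{[(tert-butyldimethylsilyl)oxy]methyl}-8-methylundec-10-en-6-yne-3,4-diol, via lithium acetylide 15 (not isolated), via TMS ether 16 (not isolated)
Conditions: 7 (1.2 equiv), n-BuLi, THF, −78 °C; BF3·OEt2; then 14, −78 °C; aq NH4Cl; then K2CO3, MeOH, rt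
Reagents that add atoms: none
Why: Yamaguchi–Hirao alkynylation: the alkynyl borate attacks the unsubstituted oxirane carbon (C5) in an SN2 opening that leaves quaternary C4 untouched, and methanolysis of the TMS ether then frees the C3 hydroxyl.

**Step 10**
Reactants: 17 (3R,4R,8S)-10-bromo-4-{[(tert-butyldimethylsilyl)oxy]methyl}-8-methylundec-10-en-6-yne-3,4-diol
Product: 18 (3R,4R,8S)-10-bromo-4-{[(tert-butyldimethylsilyl)oxy]methyl}-4-hydroxy-8-methylundec-10-en-6-yn-3-yl 2,2-dimethylpropanoate
Conditions: PivCl, pyridine, DMAP (cat.), CH2Cl2, 0 → 40 °C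
Reagents that add atoms: pivaloyl chloride, CC(C)(C)C(=O)Cl
Why: Only the secondary hydroxyl is acylated (the tertiary one is too hindered), which blocks C3–OH as a base-stable ester for steps 11–14.

**Step 11**
Reactants: 18 (3R,4R,8S)-10-bromo-4-{[(tert-butyldimethylsilyl)oxy]methyl}-4-hydroxy-8-methylundec-10-en-6-yn-3-yl 2,2-dimethylpropanoate
Product: 20 (1R)-1-[(3E,5R)-3-[(2S)-4-bromo-2-methylpent-4-en-1-ylidene]-5-{[(tert-butyldimethylsilyl)oxy]methyl}-2,2-dimethyl-1,2-oxasilolan-5-yl]propyl 2,2-dimethylpropanoate, via dimethylsilyl ether 19 (not isolated)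
Conditions: Me2SiHCl, Et3N, DMAP (cat.), CH2Cl2, 0 °C → rt; then Karstedt catalyst (1 mol % Pt), THF, rt
Reagents that add atoms: chlorodimethylsilane, C[SiH](C)Cl
Why: Tethered platinum-catalysed hydrosilylation: the Si–H on the C4 oxygen adds syn across the alkyne in a 5-exo-dig mode, which puts silicon on C6 and hydrogen on C7 on the same side and so fixes C5 and C8 cis.

**Step 12**
Reactants: 20 (the cyclic vinylsiloxane of step 11)
Product: 21 (3R,4R,6E,8S)-10-bromo-4-{[(tert-butyldimethylsilyl)oxy]methyl}-4-hydroxy-6-iodo-8-methylundeca-6,10-dien-3-yl 2,2-dimethylpropanoate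
Conditions: NIS, (CF3)2CHOH/CH2Cl2, 0 °C; then KHF2, MeOH, rt
Reagents that add atoms: N-iodosuccinimide, O=C1CCC(=O)N1I
Why: Ipso-iododesilylation of the vinylsilane with retention of alkene geometry (β-silyl cation pathway in the ionising solvent), followed by fluoride cleavage of the remaining Si–O bond, should give the (E)-vinyl iodide and free the C4 hydroxyl.

**Step 13**
Reactants: 21 (the vinyl iodide of step 12)
Product: 22 4-O-triethylsilyl ether of 21
Conditions: TESOTf, 2,6-lutidine, CH2Cl2, −78 → 0 °C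
Reagents that add atoms: triethylsilyl trifluoromethanesulfonate, CC[Si](CC)(CC)OS(=O)(=O)C(F)(F)F
Why: Silylation of the tertiary alcohol is needed here because a free γ-hydroxyl would cyclise onto the vinyl iodide under copper catalysis, and later because C4–OH must be masked in the key step.

**Step 14**
Reactants: 22 4-O-triethylsilyl ether of 21
Product: 23 (3R,4R,6E,8S)-10-bromo-4-{[(tert-butyldimethylsilyl)oxy]methyl}-6-methoxy-8-methyl-4-[(triethylsilyl)oxy]undeca-6,10-dien-3-yl 2,2-dimethylpropanoate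
Conditions: CuI (10 mol %), 3,4,7,8-tetramethyl-1,10-phenanthroline (20 mol %), Cs2CO3, MeOH (5 equiv), toluene, 80 °C
Reagents that add atoms: methanol, CO
Why: Ullmann-type copper-catalysed C–O coupling of a vinyl iodide with an aliphatic alcohol proceeds with retention at the alkene and should prefer the iodide over the hindered vinyl bromide, giving the (E)-methyl enol ether (OMe trans to C8).

**Step 15**
Reactants: 23 (the enol ether pivalate of step 14)
Product: 24 (3R,4R,6E,8S)-10-bromo-4-{[(tert-butyldimethylsilyl)oxy]methyl}-6-methoxy-8-methyl-4-[(triethylsilyl)oxy]undeca-6,10-dien-3-ol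
Conditions: DIBAL-H, CH2Cl2, −78 °C; Rochelle salt
Reagents that add atoms: none
Why: Reductive removal of the pivalate under non-acidic conditions that the enol ether, the silyl ethers and the vinyl bromide tolerate.

**Step 16**
Reactants: 24 (the C3 alcohol of step 15)
Product: 25 (4R,6E,8S)-10-bromo-4-{[(tert-butyldimethylsilyl)oxy]methyl}-6-methoxy-8-methyl-4-[(triethylsilyl)oxy]undeca-6,10-dien-3-one
Conditions: Dess–Martin periodinane, pyridine, CH2Cl2, 0 °C → rt
Reagents that add atoms: none
Why: Buffered Dess–Martin oxidation of the hindered secondary alcohol gives the ethyl ketone and erases the auxiliary C3 stereocentre.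

**Step 17**
Reactants: 26 (3S)-pent-1-yn-3-ol
Product: 28 (1Z,3S)-1-iodo-2-methylpent-1-en-3-ol, via magnesium chelate 27 (not isolated)
Conditions: MeMgBr (3 equiv), CuI (15 mol %), THF, −20 °C → rt; then I2, −78 → 0 °C; aq NH4Cl
Reagents that add atoms: methylmagnesium bromide, C[Mg]Br; iodine, II
Why: Copper-catalysed anti-carbomagnesiation of the propargylic alkoxide gives a five-membered magnesium chelate (methyl on C12, magnesium on C11 cis to the carbinol carbon), and iodinolysis with retention gives the (Z)-vinyl iodide; C13 comes unchanged from the starting alcohol.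

**Step 18**
Reactants: 28 (1Z,3S)-1-iodo-2-methylpent-1-en-3-ol
Product: 29 (1Z,3S)-2-methyl-1-(4,4,5,5-tetramethyl-1,3,2-dioxaborolan-2-yl)pent-1-en-3-ol
Conditions: B2pin2, PdCl2(PPh3)2 (3 mol %), PPh3, KOPh, toluene, 50 °C
Reagents that add atoms: bis(pinacolato)diboron, CC1(C)OB(OC1(C)C)B1OC(C)(C)C(C)(C)O1
Why: Miyaura borylation of an alkenyl iodide proceeds with retention of the (Z) geometry, and the weak phenoxide base avoids homocoupling.

**Step 19**
Reactants: 25 (the ethyl ketone of step 16); 29 (the alkenylboronate of step 18)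
Product: 30 (4R,6E,8S,11Z,13S)-4-{[(tert-butyldimethylsilyl)oxy]methyl}-13-hydroxy-6-methoxy-8,12-dimethyl-10-methylidene-4-[(triethylsilyl)oxy]pentadeca-6,11-dien-3-one
Conditions: Pd(dppf)Cl2 (10 mol %), AsPh3, Cs2CO3, DMF/H2O, rt
Reagents that add atoms: none
Why: Suzuki–Miyaura coupling of the 2-bromo-1-alkene with the (Z)-alkenylboronate forms C10–C11 with retention at both partners and gives the 2-substituted diene; the free C13 hydroxyl needs no protection.

**Step 20**
Reactants: 30 (the seco hydroxy ketone of step 19)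
Product: 31 13-O-(1H-imidazole-1-carbonyl) derivative of 30
Conditions: CDI, CH2Cl2, rt
Reagents that add atoms: 1,1'-carbonyldiimidazole, O=C(n1ccnc1)n1ccnc1
Why: The only free hydroxyl is converted into its imidazole-1-carboxylate, which brings in C1 as a moderately reactive acyl donor that survives isolation.

**Step 21**
Reactants: 31 13-O-(1H-imidazole-1-carbonyl) derivative of 30
Product: 34 (3R,5R,7E,9S,12Z,14S)-5-{[(tert-butyldimethylsilyl)oxy]methyl}-14-ethyl-7-methoxy-3,9,13-trimethyl-11-methylidene-5-[(triethylsilyl)oxy]-1-oxacyclotetradeca-7,12-diene-2,4-dione, via ketone enolate 32 (not isolated), via lactone enolate 33 (not isolated)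
Conditions: LiHMDS (3 equiv), THF, −78 → −20 °C, 31 added over 8 h (final 0.5 mM); AcOH, −78 °C; pH 7 buffer
Reagents that add atoms: none
Why: LiHMDS removes the only acidic proton of 31 (C2–H; C4 is fully substituted, so the C3 ketone has one enolisable side) to give the (Z)-lithium enolate, whose carbon attacks the carbamate carbonyl C1 and expels imidazolide; imidazolide and excess base then deprotonate the 2-methyl-3-oxo lactone, which makes the addition–elimination irreversible. The closest known reaction types are the Dieckmann/Claisen macrocyclisation of diesters and the C-acylation of ketone lithium enolates with alkyl imidazole-1-carboxylates, and lithium enolates of tertiary α-silyloxy ethyl ketones are well behaved at low temperature. The 14-membered ring closes in a 14-exo-trig mode at the carbonyl carbon, helped by the ring-cis trisubstituted alkenes C6=C7 and C11=C12 and by quaternary C4, which bend the chain. The new stereocentre C2 lies between two carbonyls; it is set on protonation of the chelated enolate 33 and by equilibration through the enol, so the macrocycle decides it under thermodynamic control. The step needs C- over O-acylation (lithium counter-ion and imidazolide leaving group; any enol carbonate would be returned to the enolate by imidazolide) and ring closure over oligomerisation (slow addition, high dilution); no other acidic or electrophilic site competes because both hydroxyls are silylated.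

**Step 22**
Reactants: 34 (the bis-silyl macrolactone of step 21)
Product: 35 (3R,5R,7E,9S,12Z,14S)-14-ethyl-5-hydroxy-5-(hydroxymethyl)-7-methoxy-3,9,13-trimethyl-11-methylidene-1-oxacyclotetradeca-7,12-diene-2,4-dione
Conditions: TASF, DMF/H2O, 0 °C → rt; pH 7 buffer
Reagents that add atoms: none
Why: Fluoride cleavage of both silyl ethers under near-neutral conditions should spare the acid-labile enol ether and the base-labile 3-oxo lactone.

**Compound list**

1 | (R)-4-benzyl-3-propanoyl-1,3-oxazolidin-2-one | CCC(=O)N1[C@H](Cc2ccccc2)COC1=O | starting material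
2 | 2,3-dibromoprop-1-ene | C=C(Br)CBr | starting material
3 | sodium (Z)-enolate of 1 | [Na+].C/C=C(\[O-])N1[C@H](Cc2ccccc2)COC1=O | intermediate
4 | (R)-4-benzyl-3-[(2S)-4-bromo-2-methylpent-4-enoyl]-1,3-oxazolidin-2-one | C=C(Br)C[C@H](C)C(=O)N1[C@H](Cc2ccccc2)COC1=O | intermediate
5 | (2S)-4-bromo-2-methylpent-4-en-1-ol | C=C(Br)C[C@H](C)CO | intermediate
6 | (2S)-4-bromo-2-methylpent-4-enal | C=C(Br)C[C@H](C)C=O | intermediate
7 | (3S)-5-bromo-3-methylhex-5-en-1-yne | C=C(Br)C[C@H](C)C#C | intermediate
8 | 2-bromoprop-2-en-1-ol | C=C(Br)CO | starting material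
9 | propanal | CCC=O | starting material
10 | lithium 2-lithioprop-2-en-1-olate | [Li]OCC([Li])=C | intermediate
11 | (±)-2-methylidenepentane-1,3-diol | CCC(O)C(=C)CO | intermediate
12 | (±)-2-{[(tert-butyldimethylsilyl)oxy]methyl}pent-1-en-3-ol | CCC(O)C(=C)CO[Si](C)(C)C(C)(C)C | intermediate
13 | (1R)-1-[(2R)-2-{[(tert-butyldimethylsilyl)oxy]methyl}oxiran-2-yl]propan-1-ol | CC[C@@H](O)[C@]1(CO[Si](C)(C)C(C)(C)C)CO1 | intermediate
14 | trimethylsilyl ether of 13 | CC[C@@H](O[Si](C)(C)C)[C@]1(CO[Si](C)(C)C(C)(C)C)CO1 | intermediate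
15 | lithium acetylide of 7 | [Li]C#C[C@@H](C)CC(Br)=C | intermediate
16 | 3-O-trimethylsilyl ether of 17 | CC[C@@H](O[Si](C)(C)C)[C@](O)(CO[Si](C)(C)C(C)(C)C)CC#C[C@@H](C)CC(Br)=C | intermediate
17 | (3R,4R,8S)-10-bromo-4-{[(tert-butyldimethylsilyl)oxy]methyl}-8-methylundec-10-en-6-yne-3,4-diol | CC[C@@H](O)[C@](O)(CO[Si](C)(C)C(C)(C)C)CC#C[C@@H](C)CC(Br)=C | intermediate
18 | 3-O-pivalate of 17 | CC[C@@H](OC(=O)C(C)(C)C)[C@](O)(CO[Si](C)(C)C(C)(C)C)CC#C[C@@H](C)CC(Br)=C | intermediate
19 | 4-O-dimethylsilyl ether of 18 | CC[C@@H](OC(=O)C(C)(C)C)[C@](O[SiH](C)C)(CO[Si](C)(C)C(C)(C)C)CC#C[C@@H](C)CC(Br)=C | intermediate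
20 | cyclic vinylsiloxane (1,2-oxasilolane with exocyclic (E)-alkene, Si on C6) | CC[C@@H](OC(=O)C(C)(C)C)[C@]1(CO[Si](C)(C)C(C)(C)C)C/C(=C\[C@@H](C)CC(Br)=C)[Si](C)(C)O1 | intermediate
21 | (3R,4R,6E,8S)-6-iodo vinyl iodide with free C4–OH | CC[C@@H](OC(=O)C(C)(C)C)[C@](O)(CO[Si](C)(C)C(C)(C)C)C/C(I)=C\[C@@H](C)CC(Br)=C | intermediate
22 | 4-O-triethylsilyl ether of 21 | CC[C@@H](OC(=O)C(C)(C)C)[C@](O[Si](CC)(CC)CC)(CO[Si](C)(C)C(C)(C)C)C/C(I)=C\[C@@H](C)CC(Br)=C | intermediate
23 | (6E)-methyl enol ether pivalate | CC[C@@H](OC(=O)C(C)(C)C)[C@](O[Si](CC)(CC)CC)(CO[Si](C)(C)C(C)(C)C)C/C(OC)=C\[C@@H](C)CC(Br)=C | intermediate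
24 | C3 alcohol from 23 | CC[C@@H](O)[C@](O[Si](CC)(CC)CC)(CO[Si](C)(C)C(C)(C)C)C/C(OC)=C\[C@@H](C)CC(Br)=C | intermediate
25 | (4R,6E,8S)-ethyl ketone with vinyl bromide | CCC(=O)[C@](O[Si](CC)(CC)CC)(CO[Si](C)(C)C(C)(C)C)C/C(OC)=C\[C@@H](C)CC(Br)=C | intermediate
26 | (3S)-pent-1-yn-3-ol | C#C[C@@H](O)CC | starting material
27 | (S)-5-ethyl-4-methyl-2,5-dihydro-1,2-oxamagnesole (vinylmagnesium alkoxide chelate) | CC[C@@H]1O[Mg]C=C1C | intermediate
28 | (1Z,3S)-1-iodo-2-methylpent-1-en-3-ol | I/C=C(/C)[C@@H](O)CC | intermediate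
29 | (1Z,3S)-2-methyl-1-(4,4,5,5-tetramethyl-1,3,2-dioxaborolan-2-yl)pent-1-en-3-ol | CC1(C)OB(/C=C(/C)[C@@H](O)CC)OC1(C)C | intermediate
30 | seco hydroxy ketone (4R,6E,8S,11Z,13S) | CCC(=O)[C@](O[Si](CC)(CC)CC)(CO[Si](C)(C)C(C)(C)C)C/C(OC)=C\[C@@H](C)CC(=C)/C=C(/C)[C@@H](O)CC | intermediate
31 | 13-O-(1H-imidazole-1-carbonyl) derivative of 30 | CCC(=O)[C@](O[Si](CC)(CC)CC)(CO[Si](C)(C)C(C)(C)C)C/C(OC)=C\[C@@H](C)CC(=C)/C=C(/C)[C@@H](OC(=O)n1ccnc1)CC | intermediate
32 | lithium (Z)-enolate of 31 | [Li+].C/C=C(\[O-])[C@](O[Si](CC)(CC)CC)(CO[Si](C)(C)C(C)(C)C)C/C(OC)=C\[C@@H](C)CC(=C)/C=C(/C)[C@@H](OC(=O)n1ccnc1)CC | intermediate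
33 | lithium enolate of 34 | [Li+].C=C1/C=C(/C)[C@H](CC)OC(=O)/C(C)=C(\[O-])[C@](O[Si](CC)(CC)CC)(CO[Si](C)(C)C(C)(C)C)C/C(OC)=C\[C@@H](C)C1 | intermediate
34 | bis-silyl macrolactone (3R,5R,7E,9S,12Z,14S) | C=C1/C=C(/C)[C@H](CC)OC(=O)[C@H](C)C(=O)[C@](O[Si](CC)(CC)CC)(CO[Si](C)(C)C(C)(C)C)C/C(OC)=C\[C@@H](C)C1 | intermediate
35 | (3R,5R,7E,9S,12Z,14S)-14-ethyl-5-hydroxy-5-(hydroxymethyl)-7-methoxy-3,9,13-trimethyl-11-methylidene-1-oxacyclotetradeca-7,12-diene-2,4-dione | C=C1/C=C(/C)[C@H](CC)OC(=O)[C@H](C)C(=O)[C@](O)(CO)C/C(OC)=C\[C@@H](C)C1 | target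

**Step count**

Total: 22 steps. Longest linear sequence: 16 steps (1–4, 9–16, 19–22; the branch 5–8 is equally long).

**Steps most likely to fail**

Step 21. The ring closure may lose to intermolecular acylation, to O-acylation that does not revert, or to silyl migration in the enolate on warming. The fallback makes the C1–C2 bond intermolecularly and closes the ring at C10–C11, setting out from 25 and 29 and coming back at 34. Boronate 29 is treated with CDI to give its imidazole-1-carboxylate F1. The lithium enolate of ketone 25 (LiHMDS, THF, −78 °C) is C-acylated with F1 to give the open-chain 2-methyl-3-oxo ester F2 as both C2 epimers. An intramolecular Suzuki–Miyaura coupling of the vinyl bromide and the alkenylboronate in F2 (Pd(dppf)Cl2, AsPh3, Cs2CO3, DMF/H2O, high dilution) then gives 34, in which C2 equilibrates as in the main route.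

Step 14. Oxidative addition and alkoxide transfer at the hindered trisubstituted iodide may be slow, so that reaction at the vinyl bromide or protodeiodination competes. The fallback sets out from 22 and comes back at 23. Miyaura borylation of 22 (B2pin2, PdCl2(dppf), KOAc, dioxane) gives the alkenyl pinacolboronate F3, which is etherified with methanol under oxidative Chan–Lam–Evans conditions (Cu(OAc)2, Et3N, MeOH, O2, rt) with retention of geometry.

Step 12. Ipso-iodination of the alkoxy(vinyl)silane may lose alkene geometry or give protodesilylation. The fallback reaches the enol ether by an epoxysilane/Peterson sequence without the iodide; it sets out from 20, bypasses 21 and 22, and comes back at 23. Epoxidation of 20 (mCPBA, NaHCO3) gives the spiro epoxysilane F4 (both faces, C5 and C8 cis on the oxirane). Acid-catalysed methanolysis (MeOH, PPTS) opens it with inversion at the silicon-bearing C6 to the α-methoxy-β-hydroxysilane F5. Base-induced syn-Peterson elimination (KH, THF; aqueous work-up) gives the (E)-enol ether tertiary alcohol F6, and TESOTf/2,6-lutidine converts it into 23.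

**Further compounds**

F1 | step 21 | (1Z,3S)-2-methyl-1-(4,4,5,5-tetramethyl-1,3,2-dioxaborolan-2-yl)pent-1-en-3-yl 1H-imidazole-1-carboxylate | CC1(C)OB(/C=C(/C)[C@@H](OC(=O)n2ccnc2)CC)OC1(C)C
F2 | step 21 | open-chain 2-methyl-3-oxo ester carrying the vinyl bromide and the alkenylboronate (C2 epimers) | CC(C(=O)O[C@@H](CC)/C(C)=C\B1OC(C)(C)C(C)(C)O1)C(=O)[C@](O[Si](CC)(CC)CC)(CO[Si](C)(C)C(C)(C)C)C/C(OC)=C\[C@@H](C)CC(Br)=C
F3 | step 14 | C6 alkenyl pinacolboronate from 22 | CC[C@@H](OC(=O)C(C)(C)C)[C@](O[Si](CC)(CC)CC)(CO[Si](C)(C)C(C)(C)C)C/C(=C\[C@@H](C)CC(Br)=C)B1OC(C)(C)C(C)(C)O1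
F4 | step 12 | spiro epoxysilane from 20 (oxirane centres as a mixture of the two face isomers) | CC[C@@H](OC(=O)C(C)(C)C)[C@]1(CO[Si](C)(C)C(C)(C)C)CC2(OC2[C@@H](C)CC(Br)=C)[Si](C)(C)O1
F5 | step 12 | α-methoxy-β-hydroxysilane from F4 (C6 and C7 as the corresponding mixture) | CC[C@@H](OC(=O)C(C)(C)C)[C@]1(CO[Si](C)(C)C(C)(C)C)CC(OC)(C(O)[C@@H](C)CC(Br)=C)[Si](C)(C)O1
F6 | step 12 | (6E)-methyl enol ether with free C4 hydroxyl | CC[C@@H](OC(=O)C(C)(C)C)[C@](O)(CO[Si](C)(C)C(C)(C)C)C/C(OC)=C\[C@@H](C)CC(Br)=C
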